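All runs were generated by integration for an exercise.

The one constant I need is not given, so I read it from the earlier runs. Late in the autumn run the isomer of the product wanders, at 1.5 % and then 3.3 %, so I replace that stretch of the curve by its mean and turn it into a concentration:

[isomer of the product] = 2.40 % × 0.12 M = 2.88 mM

I call this the floor: the late concentration of isomer of the product, supposed the same at any charge, the end state of thermodynamic control. The summer mean of 0.800 % gives 4.00 mM, but there a reading's scatter is worth 2.50 mM against 0.600 mM in autumn, so I keep the autumn value.

Turned round: if the isomer were a fixed percentage of the charge instead, the two means would agree. They lie 1.6 percentage points apart, more than the 0.5 points scatter of that gap.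

| flask | solid substrate | remark | time |
|---|---|---|---|
| autumn | 0.12 M | run made earlier |  |
| summer | 0.50 M | run made earlier |  |
| flask | 0.25 M |  | 15 d |

| run | time / d | target / % | isomer of the product / % |
|---|---|---|---|
| autumn | 0.833 | 69.7 | 19.5 |
| autumn | 2.50 | 90.8 | 5.9 |
| autumn | 4.00 | 95.2 | 2.7 |
| autumn | 6.00 | 96.9 | 1.5 |
| autumn | 10.0 | 95.4 | 3.3 |
| summer | 0.833 | 48.0 | 17.1 |
| summer | 2.50 | 90.5 | 6.4 |
| summer | 4.00 | 96.1 | 1.8 |
| summer | 6.00 | 97.2 | 0.9 |
| summer | 10.0 | 96.9 | 0.7 |

(each reading ± 0.5 percentage points)

- at the start none of the solid substrate is in solution
- a reading or a percentage of target counts all its forms, free or not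

- share of target in target plus isomer of the product at 3.0 h
- share of target in target plus isomer of the product at 15 d

For this flask I reckon, taking target as nearly the rest:

isomer of the product = floor / 0.25 M = 1.15 %, share = 98.8 %

The forecast gives 67 % (52 % to 78 %) for the early share and 98.5 % (97.4 % to 99.2 %) for the late one, the late one on the ground that a nearly fixed late concentration of isomer “fits saturated target in equilibrium with isomer”. Its late share lies slightly below mine.

The flask gives 63.9 % and 98.9 %.

    crystals ⇌ target, rate k1*(cs1 - [target]) while solid is left; crystals form when [target] > cs1 (solubility = 2.90 mM, k = 0.720 min⁻¹)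
    starting material + intermediate → side product (k = 6.50 × 10⁻⁴ M⁻¹ min⁻¹)
    intermediate ⇌ isomer of the product (K = 2.70, k = 0.00320 min⁻¹)
    starting material → intermediate (k = 0.00270 min⁻¹)
    intermediate ⇌ target (K = 2.80, k = 0.00570 min⁻¹)
    solid substrate ⇌ starting material, rate k6*(cs6 - [starting material]) while solid is left; crystals form when [starting material] > cs6 (solubility = 0.180 M, k = 0.00700 min⁻¹)

It holds 1.12 % of isomer of the product at 15.0 d, and ten times as long changes nothing; the floor had said 1.15 %. In the neighbour flask with 0.42 M of solid substrate, the floor gives 0.686 % of isomer and a share of 99.3 %; the computed share is 99.3 %.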